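The quinone ring is assembled, not taken from an arene. Its C1(=O)–C2(OMe)=C3H–C4(=O) half is the four-membered ring of a squarate-derived 4-hydroxycyclobutenone; the C5H=C6(hexaprenyl) edge is the C≡C bond of an all-E hexaprenylacetylene. Thermolysis opens the cyclobutenone to an enynylketene, which closes to the six-membered ring and delivers the 1,4-dione directly at the quinone oxidation level, with methoxy and chain flanking the same carbonyl (Moore rearrangement). The precursor, racemic 4-hydroxy-2-methoxy-4-alkynylcyclobut-2-enone, comes from dimethyl squarate by acetylide addition and a hydride-based 1,3-carbonyl transposition; the C30 chain comes from two farnesyl units by sulfone coupling.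

Key step: step 10

Remark: the target has no stereocentre; its stereochemical content is the five E trisubstituted C=C bonds of the side chain. Four are taken from (2E,6E)-farnesyl building blocks and one is set in step 1.

Step 1
Reactants: 1 (2E,6E)-farnesyl acetate
Product: 2 (2E,6E,10E)-12-hydroxy-3,7,11-trimethyldodeca-2,6,10-trien-1-yl acetate
Conditions: SeO2 (cat.), t-BuOOH, salicylic acid (cat.), CH2Cl2, 0 °C to rt, stopped at partial conversion
Reagents that add atoms: tert-butyl hydroperoxide, CC(C)(C)OO (oxygen delivered through catalytic selenium dioxide, O=[Se]=O)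
Why: SeO2 allylic oxidation (ene reaction, then [2,3]-sigmatropic shift) should hydroxylate the E-methyl group of the terminal isopropylidene unit, which sets the 10E double bond, while the 2,3-alkene is deactivated by the allylic acetate.

Step 2
Reactants: 2 (2E,6E,10E)-12-hydroxy-3,7,11-trimethyldodeca-2,6,10-trien-1-yl acetate
Product: 3 (2E,6E,10E)-12-bromo-3,7,11-trimethyldodeca-2,6,10-trien-1-yl acetate
Conditions: CBr4, PPh3, CH2Cl2, 0 °C
Reagents that add atoms: carbon tetrabromide, BrC(Br)(Br)Br
Why: Appel bromination of a primary allylic alcohol proceeds by SN2 displacement under neutral conditions, so the acetate and the E double bonds should be untouched.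

Step 3
Reactants: 4 (2E,6E)-farnesyl bromide
Product: 5 (2E,6E)-farnesyl p-tolyl sulfone
Conditions: TolSO2Na, DMF, rt
Reagents that add atoms: sodium p-toluenesulfinate, Cc1ccc(cc1)S(=O)[O-].[Na+]
Why: S-alkylation of a sulfinate by a primary allylic bromide (SN2) is a standard sulfone synthesis and keeps the 2E geometry.

Step 4
Reactants: 5 (2E,6E)-farnesyl p-tolyl sulfone; 3 (2E,6E,10E)-12-bromo-3,7,11-trimethyldodeca-2,6,10-trien-1-yl acetate
Product: 7 (2E,6E,10E,14E,18E)-3,7,11,15,19,23-hexamethyl-13-(p-tolylsulfonyl)tetracosa-2,6,10,14,18,22-hexaen-1-yl acetate (racemic at C13), via lithiated sulfone 6 (not isolated)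
Conditions: n-BuLi, THF–DMPU, −78 °C; then 3, −78 to −40 °C
Reagents that add atoms: none
Why: α-Alkylation of a sulfonyl-stabilised allyl anion by an allylic bromide (Julia-type sulfone coupling) joins the two C15 units head to tail, the soft carbanion should prefer SN2 at the bromide over attack on the acetate at −78 °C, and the racemic C13 stereocentre is removed in step 5.

Step 5
Reactants: 7 (2E,6E,10E,14E,18E)-3,7,11,15,19,23-hexamethyl-13-(p-tolylsulfonyl)tetracosa-2,6,10,14,18,22-hexaen-1-yl acetate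
Product: 9 (2E,6E,10E,14E,18E)-3,7,11,15,19,23-hexamethyltetracosa-2,6,10,14,18,22-hexaen-1-ol (all-E hexaprenol), via hydroxy sulfone lithium alkoxide 8 (not isolated)
Conditions: LiEt3BH, THF, −78 to 0 °C (acetate cleavage); then PdCl2(dppp) (cat.), LiEt3BH, 0 °C to rt
Reagents that add atoms: none
Why: The hydride first cleaves the acetate, so no allylic ester is left for palladium, and the Pd-catalysed hydride desulfonylation of the allylic sulfone then delivers hydride to the less substituted π-allyl terminus, which should keep the 14E trisubstituted alkene in place.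

Step 6
Reactants: 9 all-E hexaprenol
Product: 10 (2E,6E,10E,14E,18E)-1-bromo-3,7,11,15,19,23-hexamethyltetracosa-2,6,10,14,18,22-hexaene (hexaprenyl bromide)
Conditions: PBr3, Et2O, −10 to 0 °C
Reagents that add atoms: phosphorus tribromide, BrP(Br)Br
Why: Bromination of a primary polyprenol with PBr3 at low temperature is the standard route to polyprenyl bromides and should retain the 2E geometry.

Step 7
Reactants: 10 hexaprenyl bromide
Product: 11 (4E,8E,12E,16E,20E)-5,9,13,17,21,25-hexamethylhexacosa-4,8,12,16,20,24-hexaen-1-yne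
Conditions: HC≡CMgBr (3 equiv), CuCl (cat.), THF, 0 °C to rt
Reagents that add atoms: ethynylmagnesium bromide, C#C[Mg]Br
Why: Copper-catalysed coupling of an alkynyl Grignard reagent with a primary prenyl-type bromide should occur at the unhindered α-carbon to give the skipped 1,4-enyne, and the excess of Grignard reagent suppresses double alkylation.

Step 8
Reactants: 11 (4E,8E,12E,16E,20E)-5,9,13,17,21,25-hexamethylhexacosa-4,8,12,16,20,24-hexaen-1-yne; 12 dimethyl squarate (3,4-dimethoxycyclobut-3-ene-1,2-dione)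
Product: 15 rac-2,3-dimethoxy-4-[(4E,8E,12E,16E,20E)-5,9,13,17,21,25-hexamethylhexacosa-4,8,12,16,20,24-hexaen-1-yn-1-yl]-4-(trimethylsilyloxy)cyclobut-2-en-1-one, via lithium acetylide 13 (not isolated), via lithium alkoxide adduct 14 (not isolated)
Conditions: n-BuLi, THF, −78 °C; 12, −78 °C; then TMSCl, −78 to 0 °C
Reagents that add atoms: chlorotrimethylsilane, C[Si](C)(C)Cl
Why: 1,2-Addition of a lithium acetylide to one of the two equivalent carbonyls of the symmetrical squarate is the standard entry to 4-hydroxycyclobutenones, silylation of 14 in the same flask protects the tertiary propargylic oxygen for step 9, and the racemic carbinol centre is destroyed in step 10.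

Step 9
Reactants: 15 rac-2,3-dimethoxy-4-(polyprenylethynyl)-4-(trimethylsilyloxy)cyclobut-2-en-1-one
Product: 18 rac-4-hydroxy-2-methoxy-4-[(4E,8E,12E,16E,20E)-5,9,13,17,21,25-hexamethylhexacosa-4,8,12,16,20,24-hexaen-1-yn-1-yl]cyclobut-2-en-1-one, via cyclobutenol 16 (not isolated), via transposed silyl ether 17 (not isolated)
Conditions: DIBAL-H, CH2Cl2, −78 °C; then 1 M HCl, THF, 0 °C, until the silyl ether is cleaved
Reagents that add atoms: water, O
Why: Stork–Danheiser-type 1,3-carbonyl transposition, in which 1,2-reduction of the vinylogous ester carbonyl gives 16 (formed as its aluminium alkoxide, diastereomers converge), acid ionises the free secondary allylic C–O with help from the 3-methoxy group, water adds at C3 and methanol is lost, so the former C3 becomes the carbonyl and the former carbonyl carbon becomes the ring CH, the silyl ether shielding the tertiary propargylic C–O until the transposition is over.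

Step 10
Reactants: 18 rac-4-hydroxy-2-methoxy-4-(polyprenylethynyl)cyclobut-2-en-1-one
Product: 21 2-methoxy-6-[(2E,6E,10E,14E,18E)-3,7,11,15,19,23-hexamethyltetracosa-2,6,10,14,18,22-hexaen-1-yl]cyclohexa-2,5-diene-1,4-dione, via enynylketene 19 (not isolated), via phenoxyl aryl diradical 20 (not isolated)
Conditions: degassed toluene (0.01 M), 110 °C
Reagents that add atoms: none
Why: Heating should trigger conrotatory 4π-electrocyclic opening of the C(=O)–C(OH) bond of the cyclobutenone, the hydroxyl rotating outward so that the alkynyl group lies cis to the ketene in 19. The ketene carbon then bonds to the distal alkyne carbon in a six-membered closure with the alkyne inside the new ring (6-endo-dig type) to give diradical 20, and transfer of the hydroxyl hydrogen to the adjacent ring carbon radical gives the quinone; the closest known reaction type is the Moore rearrangement of 4-alkynyl-4-hydroxycyclobutenones. No stereocentre is created, and the racemic carbinol carbon becomes the C4 carbonyl. The step needs six- over five-membered closure, which the non-radical-stabilising CH2 substituent on the alkyne terminus should secure, and it needs the 2-methoxy/3-H arrangement of 18, which places OMe and the chain on the two flanks of the ketene-derived carbonyl. The isolated trisubstituted alkenes should be spectators under neutral thermolysis at high dilution, and the step is an isomerisation with no by-product.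

Compound list
1 | (2E,6E)-farnesyl acetate | CC(=O)OC/C=C(\C)CC/C=C(\C)CCC=C(C)C | starting material
2 | (2E,6E,10E)-12-hydroxy-3,7,11-trimethyldodeca-2,6,10-trien-1-yl acetate | CC(=O)OC/C=C(\C)CC/C=C(\C)CC/C=C(\C)CO | intermediate
3 | (2E,6E,10E)-12-bromo-3,7,11-trimethyldodeca-2,6,10-trien-1-yl acetate | CC(=O)OC/C=C(\C)CC/C=C(\C)CC/C=C(\C)CBr | intermediate
4 | (2E,6E)-farnesyl bromide | BrC/C=C(\C)CC/C=C(\C)CCC=C(C)C | starting material
5 | (2E,6E)-farnesyl p-tolyl sulfone | Cc1ccc(cc1)S(=O)(=O)C/C=C(\C)CC/C=C(\C)CCC=C(C)C | intermediate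
6 | α-lithio derivative of sulfone 5 (not isolated) | [Li]C(/C=C(\C)CC/C=C(\C)CCC=C(C)C)S(=O)(=O)c1ccc(C)cc1 | intermediate
7 | (2E,6E,10E,14E,18E)-3,7,11,15,19,23-hexamethyl-13-(p-tolylsulfonyl)tetracosa-2,6,10,14,18,22-hexaen-1-yl acetate, racemic at C13 | CC(=O)OC/C=C(\C)CC/C=C(\C)CC/C=C(\C)CC(/C=C(\C)CC/C=C(\C)CCC=C(C)C)S(=O)(=O)c1ccc(C)cc1 | intermediate
8 | lithium alkoxide of the C30 13-(p-tolylsulfonyl) hexaenol, racemic at C13 (not isolated) | [Li]OC/C=C(\C)CC/C=C(\C)CC/C=C(\C)CC(/C=C(\C)CC/C=C(\C)CCC=C(C)C)S(=O)(=O)c1ccc(C)cc1 | intermediate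
9 | (2E,6E,10E,14E,18E)-3,7,11,15,19,23-hexamethyltetracosa-2,6,10,14,18,22-hexaen-1-ol (all-E hexaprenol) | OC/C=C(\C)CC/C=C(\C)CC/C=C(\C)CC/C=C(\C)CC/C=C(\C)CCC=C(C)C | intermediate
10 | (2E,6E,10E,14E,18E)-1-bromo-3,7,11,15,19,23-hexamethyltetracosa-2,6,10,14,18,22-hexaene (hexaprenyl bromide) | BrC/C=C(\C)CC/C=C(\C)CC/C=C(\C)CC/C=C(\C)CC/C=C(\C)CCC=C(C)C | intermediate
11 | (4E,8E,12E,16E,20E)-5,9,13,17,21,25-hexamethylhexacosa-4,8,12,16,20,24-hexaen-1-yne | C#CC/C=C(\C)CC/C=C(\C)CC/C=C(\C)CC/C=C(\C)CC/C=C(\C)CCC=C(C)C | intermediate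
12 | dimethyl squarate (3,4-dimethoxycyclobut-3-ene-1,2-dione) | COC1=C(OC)C(=O)C1=O | starting material
13 | lithium acetylide of enyne 11 (not isolated) | [Li]C#CC/C=C(\C)CC/C=C(\C)CC/C=C(\C)CC/C=C(\C)CC/C=C(\C)CCC=C(C)C | intermediate
14 | lithium alkoxide of rac-4-hydroxy-2,3-dimethoxy-4-(polyprenylethynyl)cyclobut-2-en-1-one (not isolated) | [Li]OC1(C#CC/C=C(\C)CC/C=C(\C)CC/C=C(\C)CC/C=C(\C)CC/C=C(\C)CCC=C(C)C)C(OC)=C(OC)C1=O | intermediate
15 | rac-2,3-dimethoxy-4-[(4E,8E,12E,16E,20E)-5,9,13,17,21,25-hexamethylhexacosa-4,8,12,16,20,24-hexaen-1-yn-1-yl]-4-(trimethylsilyloxy)cyclobut-2-en-1-one | C[Si](C)(C)OC1(C#CC/C=C(\C)CC/C=C(\C)CC/C=C(\C)CC/C=C(\C)CC/C=C(\C)CCC=C(C)C)C(OC)=C(OC)C1=O | intermediate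
16 | 2,3-dimethoxy-4-(polyprenylethynyl)-4-(trimethylsilyloxy)cyclobut-2-en-1-ol, racemic mixture of diastereomers (not isolated) | C[Si](C)(C)OC1(C#CC/C=C(\C)CC/C=C(\C)CC/C=C(\C)CC/C=C(\C)CC/C=C(\C)CCC=C(C)C)C(OC)=C(OC)C1O | intermediate
17 | rac-2-methoxy-4-(polyprenylethynyl)-4-(trimethylsilyloxy)cyclobut-2-en-1-one (not isolated) | C[Si](C)(C)OC1(C#CC/C=C(\C)CC/C=C(\C)CC/C=C(\C)CC/C=C(\C)CC/C=C(\C)CCC=C(C)C)C=C(OC)C1=O | intermediate
18 | rac-4-hydroxy-2-methoxy-4-[(4E,8E,12E,16E,20E)-5,9,13,17,21,25-hexamethylhexacosa-4,8,12,16,20,24-hexaen-1-yn-1-yl]cyclobut-2-en-1-one | OC1(C#CC/C=C(\C)CC/C=C(\C)CC/C=C(\C)CC/C=C(\C)CC/C=C(\C)CCC=C(C)C)C=C(OC)C1=O | intermediate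
19 | 4-hydroxy-2-methoxy-4-(polyprenylethynyl)buta-1,3-dien-1-one, alkynyl cis to the ketene-bearing carbon (enynylketene, not isolated) | COC(=C=O)/C=C(\C#CC/C=C(\C)CC/C=C(\C)CC/C=C(\C)CC/C=C(\C)CC/C=C(\C)CCC=C(C)C)O | intermediate
20 | 4-hydroxy-2-hexaprenyl-6-methoxyphenoxyl-3-yl diradical (O-centred radical at C1, σ-radical at C3; not isolated) | COC1=CC(O)=[C]C(C/C=C(\C)CC/C=C(\C)CC/C=C(\C)CC/C=C(\C)CC/C=C(\C)CCC=C(C)C)=C1[O] | intermediate
21 | 2-methoxy-6-[(2E,6E,10E,14E,18E)-3,7,11,15,19,23-hexamethyltetracosa-2,6,10,14,18,22-hexaen-1-yl]cyclohexa-2,5-diene-1,4-dione | COC1=CC(=O)C=C(C/C=C(\C)CC/C=C(\C)CC/C=C(\C)CC/C=C(\C)CC/C=C(\C)CCC=C(C)C)C1=O | target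

Total step count: 10.
Longest linear sequence: 9 steps (steps 1, 2, 4, 5, 6, 7, 8, 9, 10 from farnesyl acetate 1); step 3 is a one-step branch.

Steps most likely to fail

Step 9. The silyl group may be lost before the transposition is complete, after which ionisation at the tertiary propargylic carbon competes with ionisation at the reduced carbon; the hydrolysis may also run on past the hydroxy enone towards an alkynylcyclobutenedione. The fallback avoids any transposition and sets out from 11 and 12, returning to the route at 21. Enyne 11 is bromoborated with B-bromo-9-BBN (CH2Cl2, 0 °C) to the (Z)-2-bromoalkenylborane F1, protonolysed with acetic acid to the 2-bromo-1-alkene F2, and exchanged with t-BuLi (Et2O, −78 °C) to the 2-lithio-1-alkene F3. Separately, 12 is reduced with LiAlH(OtBu)3 to 4-hydroxy-2,3-dimethoxycyclobut-2-en-1-one F4 and hydrolysed with HCl to 3-methoxycyclobut-3-ene-1,2-dione F5. F3 should add to the more electrophilic carbonyl of F5, the one that is not part of the vinylogous ester, to give the 4-alkenyl-4-hydroxy-3-methoxycyclobutenone F6. Thermolysis of F6 (toluene, 110 °C) should give, by four-membered ring opening and 6π-electrocyclisation of the dienylketene, the 2-hexaprenyl-6-methoxyhydroquinone F7, which Ag2O oxidises to 21.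

Step 10. The enynylketene may close in the five-membered mode to an alkylidenecyclopentenedione, or the σ-aryl radical may abstract hydrogen from allylic positions of the chain. The fallback replaces the diradical path by a closed-shell one and sets out from 18, returning at 21. Semihydrogenation of 18 over Lindlar catalyst with quinoline gives the (1Z)-alkenyl hydroxycyclobutenone F8. Thermolysis of F8 in toluene should lead, by ring opening and 6π-electrocyclisation, to the hydroquinone F7 already described, and Ag2O then gives 21.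

Step 7. SN2′ attack at the tertiary allylic terminus, erosion of the 4E geometry through copper-allyl species, or double alkylation of acetylene may lower the yield of the linear enyne. The fallback uses an uncatalysed SN2 reaction of a capped acetylide and sets out from 10, returning at 11. Lithium (trimethylsilyl)acetylide in THF–DMPU (−78 to 0 °C) should displace the bromide directly to give the silyl-capped enyne F9, and K2CO3 in methanol removes the silyl group to give 11.

Further compounds
F1 | step 9 | 9-[(1Z,4E,8E,12E,16E,20E)-2-bromo-5,9,13,17,21,25-hexamethylhexacosa-1,4,8,12,16,20,24-heptaen-1-yl]-9-borabicyclo[3.3.1]nonane | Br/C(C/C=C(\C)CC/C=C(\C)CC/C=C(\C)CC/C=C(\C)CC/C=C(\C)CCC=C(C)C)=C\B1C2CCCC1CCC2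
F2 | step 9 | (4E,8E,12E,16E,20E)-2-bromo-5,9,13,17,21,25-hexamethylhexacosa-1,4,8,12,16,20,24-heptaene | C=C(Br)C/C=C(\C)CC/C=C(\C)CC/C=C(\C)CC/C=C(\C)CC/C=C(\C)CCC=C(C)C
F3 | step 9 | (4E,8E,12E,16E,20E)-2-lithio-5,9,13,17,21,25-hexamethylhexacosa-1,4,8,12,16,20,24-heptaene | [Li]C(=C)C/C=C(\C)CC/C=C(\C)CC/C=C(\C)CC/C=C(\C)CC/C=C(\C)CCC=C(C)C
F4 | step 9 | rac-4-hydroxy-2,3-dimethoxycyclobut-2-en-1-one | COC1=C(OC)C(O)C1=O
F5 | step 9 | 3-methoxycyclobut-3-ene-1,2-dione | COC1=CC(=O)C1=O
F6 | step 9 | rac-4-hydroxy-3-methoxy-4-[(4E,8E,12E,16E,20E)-5,9,13,17,21,25-hexamethylhexacosa-1,4,8,12,16,20,24-heptaen-2-yl]cyclobut-2-en-1-one | O=C1C=C(OC)C1(O)C(=C)C/C=C(\C)CC/C=C(\C)CC/C=C(\C)CC/C=C(\C)CC/C=C(\C)CCC=C(C)C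
F7 | step 9 | 2-[(2E,6E,10E,14E,18E)-3,7,11,15,19,23-hexamethyltetracosa-2,6,10,14,18,22-hexaen-1-yl]-6-methoxybenzene-1,4-diol | COc1cc(O)cc(C/C=C(\C)CC/C=C(\C)CC/C=C(\C)CC/C=C(\C)CC/C=C(\C)CCC=C(C)C)c1O
F8 | step 10 | rac-4-hydroxy-2-methoxy-4-[(1Z,4E,8E,12E,16E,20E)-5,9,13,17,21,25-hexamethylhexacosa-1,4,8,12,16,20,24-heptaen-1-yl]cyclobut-2-en-1-one | OC1(/C=C\C/C=C(\C)CC/C=C(\C)CC/C=C(\C)CC/C=C(\C)CC/C=C(\C)CCC=C(C)C)C=C(OC)C1=O
F9 | step 7 | trimethyl[(4E,8E,12E,16E,20E)-5,9,13,17,21,25-hexamethylhexacosa-4,8,12,16,20,24-hexaen-1-yn-1-yl]silane | C[Si](C)(C)C#CC/C=C(\C)CC/C=C(\C)CC/C=C(\C)CC/C=C(\C)CC/C=C(\C)CCC=C(C)C
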